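**Retrosynthetic overview**
1. End game: the (Z)-allylic acetate comes from a C14 aldehyde (Still–Gennari olefination, ester reduction, acetylation), followed by global desilylation.
2. Bicycle: the C10–C11 bond is closed by a Claisen-type acylation of the dioxanone enolate with a tethered Weinreb amide; the tether fixes C11, and a CBS reduction then sets C10.
3. C11–C12 bond: intermolecular Michael addition of a 2-alkoxymalonate (C11) to N-methoxy-N-methylacrylamide; the C6–O–C11 ether comes from Rh-carbenoid O–H insertion.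
4. C6/C7: Shi epoxidation of an E-trisubstituted alkene, then 5-exo epoxy-acid lactonisation with inversion at C7; C9–C10 come from a Johnson–Claisen rearrangement on a nerol-derived allylic alcohol.
5. Ring order: epoxide → temporary γ-lactone → 1,4-dioxan-2-one → oxepane/ε-lactone (the bridged bicycle) in the C10–C11 closure.

Convention used in names: chain locants C1 (CH2OH) … C16 (CH2OAc), C17 = lactone C=O; the target is (2Z,14Z,6S,7R,10S,11R). TBDPS = tert-butyldiphenylsilyl.

**Route**

Step 1
Reactants: 1 nerol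
Product: 2 neryl TBDPS ether
Conditions: TBDPSCl, imidazole, DMF, 0 °C → rt
Reagents that add atoms: tert-butyl(chloro)diphenylsilane CC(C)(C)[Si](Cl)(c1ccccc1)c1ccccc1
Why: Silyl ether formation protects the C1 hydroxyl with a group that survives every later step and stays distinct from the C16 acetate; no stereocentre is involved.

Step 2
Reactants: 2 neryl TBDPS ether
Product: 3 racemic 6,7-epoxide
Conditions: mCPBA (1.05 equiv), CH2Cl2, −20 → 0 °C
Reagents that add atoms: 3-chloroperoxybenzoic acid OOC(=O)c1cccc(Cl)c1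
Why: Prilezhaev epoxidation prefers the more electron-rich distal trisubstituted alkene over the one shielded and deactivated by CH2OTBDPS; the racemic stereocentre is erased in steps 3–4.

Step 3
Reactants: 3 racemic 6,7-epoxide
Product: 4 racemic allylic alcohol (C6–OH with C7 isopropenyl)
Conditions: Al(Oi-Pr)3 (20 mol %), toluene, 110 °C
Reagents that add atoms: none
Why: Lewis-acid-mediated epoxide-to-allylic-alcohol isomerisation removes a proton from a gem-methyl group and gives the 2-methyl-1-en-3-ol needed for the Claisen step.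

Step 4
Reactants: 4 racemic allylic alcohol; 5 triethyl orthoacetate
Product: 7 ethyl (4E,8Z)-10-(TBDPS-oxy)-4,8-dimethyldeca-4,8-dienoate, via mixed ketene acetal 6 (not isolated)
Conditions: 5 (6 equiv), EtCO2H (cat.), 140 °C, EtOH distilled off
Reagents that add atoms: none
Why: Johnson–Claisen orthoester rearrangement through a chair transition state with the C5 chain equatorial gives the E-trisubstituted C6=C7 alkene and adds C9–C10 as the ester.

Step 5
Reactants: 7 dienoate ester
Product: 8 (6S,7S)-6,7-epoxy ester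
Conditions: ent-Shi ketone (L-fructose-derived, 30 mol %), Oxone, K2CO3, Bu4NHSO4 (cat.), MeCN/DMM–aq. borate/EDTA buffer, 0 °C
Reagents that add atoms: potassium peroxymonosulfate (Oxone) [K+].[O-]S(=O)(=O)OO
Why: Shi asymmetric epoxidation (chiral dioxirane, spiro transition state) attacks the electron-rich E-trisubstituted C6=C7 alkene, and the enantiomeric ketone delivers the (6S,7S) epoxide while the allylic-ether alkene is left alone.

Step 6
Reactants: 8 (6S,7S)-epoxy ester
Product: 10 hydroxy γ-lactone (6S,7R), via epoxy acid 9 (not isolated)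
Conditions: LiOH, THF/H2O, rt; then 1 M HCl to pH 3, 0 °C → rt
Reagents that add atoms: lithium hydroxide [Li+].[OH-]
Why: Saponification followed by acid-triggered 5-exo epoxide opening by the carboxyl group at the tertiary carbon inverts C7 (S → R) and leaves C6 (S) untouched, which fixes the C6/C7 pair of the target.

Step 7
Reactants: 10 hydroxy γ-lactone; 11 dimethyl diazomalonate
Product: 12 dimethyl 2-alkoxymalonate (C6–O–CH(CO2Me)2)
Conditions: Rh2(OAc)4 (2 mol %), benzene, 80 °C, slow addition of 11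
Reagents that add atoms: none
Why: Rhodium-carbenoid O–H insertion builds the hindered secondary ether to C11 under neutral conditions, so the lactone and the C6 configuration are not disturbed.

Step 8
Reactants: 12 dimethyl 2-alkoxymalonate; 13 N-methoxy-N-methylacrylamide
Product: 14 Michael adduct (C11 bearing two CO2Me and the C12–C14 amide arm)
Conditions: t-BuOK (0.2 equiv), THF/t-BuOH, 0 °C → rt
Reagents that add atoms: none
Why: Michael addition of the soft malonate anion to the acrylamide forms the C11–C12 bond and the fully substituted C11 under catalytic base; with two identical esters C11 is not yet stereogenic.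

Step 9
Reactants: 14 Michael adduct
Product: 16 methyl dioxanone-3-carboxylate (C11 epimers), via magnesium alkoxide 15 (not isolated)
Conditions: MeNHOMe·HCl (1.5 equiv), i-PrMgCl (3.2 equiv), THF, −20 °C → rt; cold 0.5 M HCl
Reagents that add atoms: N,O-dimethylhydroxylamine hydrochloride CNOC.Cl
Why: Weinreb aminolysis opens the unhindered γ-lactone in preference to the quaternary malonate esters, and the freed tertiary C7 alkoxide lactonises 6-exo-trig onto one ester to give the 1,4-dioxan-2-one; the C11 epimer ratio is irrelevant.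

Step 10
Reactants: 16 methyl dioxanone-3-carboxylate
Product: 17 dioxanone with C11–H (C11 epimers)
Conditions: LiCl (3 equiv), H2O (3 equiv), DMSO, 130 °C
Reagents that add atoms: none
Why: Krapcho dealkoxycarbonylation removes the spare ester by chloride demethylation and decarboxylation; C11 is re-enolised in the next step, so its configuration does not matter here.

Step 11
Reactants: 17 dioxanone with C11–H
Product: 20 bicyclic β-keto lactone (6S,7R,11R), via lithium enolate 18 (not isolated), via tetrahedral lithium alkoxide 19 (not isolated)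
Conditions: LiHMDS (1.3 equiv), THF (0.01 M), −78 → −20 °C; AcOH quench
Reagents that add atoms: none
Why: Intramolecular Claisen-type (Dieckmann-like) acylation of the lactone enolate by the C10 Weinreb amide forms C10–C11; the chelated tetrahedral adduct blocks retro-Claisen, and the C7 tether can only reach the enolate face cis to C8, which sets C11 as R.

Step 12
Reactants: 20 bicyclic β-keto lactone
Product: 21 (10S)-alcohol
Conditions: (R)-2-methyl-CBS-oxazaborolidine (0.5 equiv), catecholborane (2 equiv), toluene, −78 → −40 °C; MeOH, aqueous work-up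
Reagents that add atoms: none
Why: Corey–Bakshi–Shibata reduction treats the quaternary C11 side as the large group, so the (R)-catalyst is expected to deliver hydride to the face that gives the (10S) carbinol, though the substrate's own facial bias is uncertain and may oppose it.

Step 13
Reactants: 21 (10S)-alcohol
Product: 22 C10 triethylsilyl ether
Conditions: TESOTf, 2,6-lutidine, CH2Cl2, −78 → 0 °C
Reagents that add atoms: triethylsilyl triflate CC[Si](CC)(CC)OS(=O)(=O)C(F)(F)F
Why: Silylation of the hindered secondary alcohol prevents lactol formation, retro-aldol and aluminium chelation in the following hydride and base steps.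

Step 14
Reactants: 22 C10 triethylsilyl ether
Product: 24 C14 aldehyde, via aluminium hemiaminal 23 (not isolated)
Conditions: DIBAL-H (1.3 equiv), THF, −78 °C; aq. Rochelle salt
Reagents that add atoms: none
Why: Weinreb amide reduction stops at the chelated hemiaminal and releases the aldehyde on work-up, while the bridged lactone (α-quaternary, tertiary alkyl ester) is too hindered to react at −78 °C.

Step 15
Reactants: 24 C14 aldehyde; 25 methyl 2-[bis(2,2,2-trifluoroethoxy)phosphoryl]propanoate
Product: 27 (14Z)-α-methyl enoate, via potassium phosphonate carbanion 26 (not isolated)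
Conditions: 25, KHMDS, 18-crown-6, THF, −78 °C; then 24
Reagents that add atoms: none
Why: Still–Gennari modification of the Horner–Wadsworth–Emmons olefination gives the Z-trisubstituted enoate (ester cis to the chain) under kinetic control.

Step 16
Reactants: 27 (14Z)-α-methyl enoate
Product: 28 (14Z)-allylic alcohol
Conditions: DIBAL-H (2.5 equiv), CH2Cl2, −78 °C; aq. Rochelle salt
Reagents that add atoms: none
Why: DIBAL 1,2-reduction of the unhindered conjugated ester is much faster than attack on the hindered bridged lactone, and the alkene geometry is retained.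

Step 17
Reactants: 28 (14Z)-allylic alcohol
Product: 29 C16 acetate
Conditions: Ac2O, pyridine, DMAP (cat.), CH2Cl2, 0 °C
Reagents that add atoms: acetic anhydride CC(=O)OC(C)=O
Why: Acylation of the only free hydroxyl installs the C16 acetate.

Step 18
Reactants: 29 C16 acetate
Product: 30 target CNP0174851.1
Conditions: HF·pyridine, pyridine/THF, 0 °C → rt
Reagents that add atoms: none
Why: Fluoride-mediated cleavage of the TES and TBDPS ethers frees the C10 and C1 hydroxyls without touching the acetate, the lactone or any stereocentre.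

**Compound list**
1 | nerol, (2Z)-3,7-dimethylocta-2,6-dien-1-ol | CC(C)=CCC/C(C)=C\CO | starting material
2 | neryl tert-butyldiphenylsilyl ether | CC(C)=CCC/C(C)=C\CO[Si](c1ccccc1)(c1ccccc1)C(C)(C)C | intermediate
3 | racemic 6,7-epoxide of 2 | CC1(C)OC1CC/C(C)=C\CO[Si](c2ccccc2)(c2ccccc2)C(C)(C)C | intermediate
4 | racemic (6Z)-8-(TBDPS-oxy)-2,6-dimethylocta-1,6-dien-3-ol | C=C(C)C(O)CC/C(C)=C\CO[Si](c1ccccc1)(c1ccccc1)C(C)(C)C | intermediate
5 | triethyl orthoacetate | CC(OCC)(OCC)OCC | starting material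
6 | mixed ketene acetal (1-ethoxyvinyl ether of 4) | C=C(OCC)OC(CC/C(C)=C\CO[Si](c1ccccc1)(c1ccccc1)C(C)(C)C)C(C)=C | intermediate (not isolated)
7 | ethyl (4E,8Z)-10-(TBDPS-oxy)-4,8-dimethyldeca-4,8-dienoate | CCOC(=O)CC/C(C)=C/CC/C(C)=C\CO[Si](c1ccccc1)(c1ccccc1)C(C)(C)C | intermediate
8 | ethyl (4S,5S,8Z)-4,5-epoxy-10-(TBDPS-oxy)-4,8-dimethyldec-8-enoate, i.e. (6S,7S) in chain locants | CCOC(=O)CC[C@]1(C)O[C@H]1CC/C(C)=C\CO[Si](c2ccccc2)(c2ccccc2)C(C)(C)C | intermediate
9 | (6S,7S)-epoxy acid from 8 | OC(=O)CC[C@]1(C)O[C@H]1CC/C(C)=C\CO[Si](c2ccccc2)(c2ccccc2)C(C)(C)C | intermediate (not isolated)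
10 | (5R)-5-[(1S,4Z)-1-hydroxy-4-methyl-6-(TBDPS-oxy)hex-4-enyl]-5-methyloxolan-2-one, i.e. (6S,7R) | O[C@@H](CC/C(C)=C\CO[Si](c1ccccc1)(c1ccccc1)C(C)(C)C)[C@@]2(C)CCC(=O)O2 | intermediate
11 | dimethyl diazomalonate | COC(=O)C(=[N+]=[N-])C(=O)OC | starting material
12 | dimethyl 2-alkoxymalonate, malonate CH on the C6 oxygen of 10 (6S,7R) | COC(=O)C(O[C@@H](CC/C(C)=C\CO[Si](c1ccccc1)(c1ccccc1)C(C)(C)C)[C@@]2(C)CCC(=O)O2)C(=O)OC | intermediate
13 | N-methoxy-N-methylacrylamide | C=CC(=O)N(C)OC | starting material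
14 | Michael adduct: dimethyl 2-alkoxy-2-[3-(methoxy(methyl)amino)-3-oxopropyl]malonate (alkoxy as in 12) | COC(=O)C(CCC(=O)N(C)OC)(O[C@@H](CC/C(C)=C\CO[Si](c1ccccc1)(c1ccccc1)C(C)(C)C)[C@@]2(C)CCC(=O)O2)C(=O)OC | intermediate
15 | chloromagnesium C7-alkoxide of the lactone-opened bis(Weinreb amide) malonate | COC(=O)C(CCC(=O)N(C)OC)(O[C@@H](CC/C(C)=C\CO[Si](c1ccccc1)(c1ccccc1)C(C)(C)C)[C@](C)(O[Mg]Cl)CCC(=O)N(C)OC)C(=O)OC | intermediate (not isolated)
16 | methyl (5S,6R)-6-methyl-5-[(3Z)-3-methyl-5-(TBDPS-oxy)pent-3-enyl]-3,6-bis[3-(methoxy(methyl)amino)-3-oxopropyl]-2-oxo-1,4-dioxane-3-carboxylate (C3 epimers) | COC(=O)C1(CCC(=O)N(C)OC)O[C@@H](CC/C(C)=C\CO[Si](c2ccccc2)(c2ccccc2)C(C)(C)C)[C@@](C)(CCC(=O)N(C)OC)OC1=O | intermediate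
17 | (5S,6R)-6-methyl-5-[(3Z)-3-methyl-5-(TBDPS-oxy)pent-3-enyl]-3,6-bis[3-(methoxy(methyl)amino)-3-oxopropyl]-1,4-dioxan-2-one (C3 epimers) | CON(C)C(=O)CCC1O[C@@H](CC/C(C)=C\CO[Si](c2ccccc2)(c2ccccc2)C(C)(C)C)[C@@](C)(CCC(=O)N(C)OC)OC1=O | intermediate
18 | lithium enolate of 17 (C11=C17–OLi) | [Li+].CON(C)C(=O)CCC1=C([O-])O[C@](C)(CCC(=O)N(C)OC)[C@H](CC/C(C)=C\CO[Si](c2ccccc2)(c2ccccc2)C(C)(C)C)O1 | intermediate (not isolated)
19 | bicyclic tetrahedral adduct, lithium alkoxide of the C10 N,O-hemiaminal | [Li+].CON(C)C(=O)CC[C@@]12O[C@@H](CC/C(C)=C\CO[Si](c3ccccc3)(c3ccccc3)C(C)(C)C)[C@@](C)(CCC1([O-])N(C)OC)OC2=O | intermediate (not isolated)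
20 | bicyclic β-keto lactone (6S,7R,11R): bridged dioxanone with C10 ketone and C14 Weinreb amide | CON(C)C(=O)CC[C@@]12O[C@@H](CC/C(C)=C\CO[Si](c3ccccc3)(c3ccccc3)C(C)(C)C)[C@@](C)(CCC1=O)OC2=O | intermediate
21 | (6S,7R,10S,11R)-C10 alcohol | CON(C)C(=O)CC[C@@]12O[C@@H](CC/C(C)=C\CO[Si](c3ccccc3)(c3ccccc3)C(C)(C)C)[C@@](C)(CC[C@@H]1O)OC2=O | intermediate
22 | C10 triethylsilyl ether of 21 | CON(C)C(=O)CC[C@@]12O[C@@H](CC/C(C)=C\CO[Si](c3ccccc3)(c3ccccc3)C(C)(C)C)[C@@](C)(CC[C@@H]1O[Si](CC)(CC)CC)OC2=O | intermediate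
23 | diisobutylaluminium hemiaminal at C14 | CON(C)C(CC[C@@]12O[C@@H](CC/C(C)=C\CO[Si](c3ccccc3)(c3ccccc3)C(C)(C)C)[C@@](C)(CC[C@@H]1O[Si](CC)(CC)CC)OC2=O)O[Al](CC(C)C)CC(C)C | intermediate (not isolated)
24 | C14 aldehyde (C10–OTES, C1–OTBDPS) | O=CCC[C@@]12O[C@@H](CC/C(C)=C\CO[Si](c3ccccc3)(c3ccccc3)C(C)(C)C)[C@@](C)(CC[C@@H]1O[Si](CC)(CC)CC)OC2=O | intermediate
25 | methyl 2-[bis(2,2,2-trifluoroethoxy)phosphoryl]propanoate | COC(=O)C(C)P(=O)(OCC(F)(F)F)OCC(F)(F)F | starting material
26 | potassium carbanion of 25 | [K+].COC(=O)[C-](C)P(=O)(OCC(F)(F)F)OCC(F)(F)F | intermediate (not isolated)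
27 | (14Z)-methyl enoate | COC(=O)/C(C)=C\CC[C@@]12O[C@@H](CC/C(C)=C\CO[Si](c3ccccc3)(c3ccccc3)C(C)(C)C)[C@@](C)(CC[C@@H]1O[Si](CC)(CC)CC)OC2=O | intermediate
28 | (14Z)-allylic alcohol | OC/C(C)=C\CC[C@@]12O[C@@H](CC/C(C)=C\CO[Si](c3ccccc3)(c3ccccc3)C(C)(C)C)[C@@](C)(CC[C@@H]1O[Si](CC)(CC)CC)OC2=O | intermediate
29 | C16 acetate (C10–OTES, C1–OTBDPS) | CC(=O)OC/C(C)=C\CC[C@@]12O[C@@H](CC/C(C)=C\CO[Si](c3ccccc3)(c3ccccc3)C(C)(C)C)[C@@](C)(CC[C@@H]1O[Si](CC)(CC)CC)OC2=O | intermediate
30 | CNP0174851.1, (2Z,14Z,6S,7R,10S,11R) | CC(=O)OC/C(C)=C\CC[C@@]12O[C@@H](CC/C(C)=C\CO)[C@@](C)(CC[C@@H]1O)OC2=O | target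

**Totals and risks**
Total step count: 18. Longest linear sequence: 18 steps, from nerol.

The three steps most likely to fail are steps 9, 11 and 12.

Step 9 (selective lactone aminolysis beside two malonate esters, then relactonisation). The fallback sets out from 10 and comes back at 16, opening the lactone before any malonate is present. Compound 10 is treated with i-PrMgCl/MeNHOMe·HCl to give the diol Weinreb amide F1. Rh2(OAc)4 with 11 then inserts into the less hindered secondary C6–OH to give the hydroxy alkoxymalonate F2. Catalytic DBU in MeCN closes the tertiary alcohol onto one ester to give the cyclic alkoxymalonate F3, which still carries an acidic C11–H and adds to 13 under the same base to give 16.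

Step 11 (seven-membered bridging acylation of a tetrasubstituted enolate). The fallback sets out from 17 and comes back at 24, replacing acylation plus ketone reduction by a direct aldol. Compound 17 is O-silylated (LiHMDS, TBSCl, HMPA, THF, −78 °C) to the TBS ketene acetal F4. Both Weinreb amides are reduced (DIBAL-H, CH2Cl2, −78 °C, buffered Rochelle work-up) to the dialdehyde ketene acetal F5. BF3·OEt2 at −78 °C then triggers an intramolecular Mukaiyama aldol in which only the C10 aldehyde can reach C11, giving the bicyclic hydroxy aldehyde F6; C10 selectivity in this open transition state is not predictable, so any C10 epimer is removed by chromatography. TESCl/imidazole converts F6 into 24.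

Step 12 (facial selectivity at C10; catalyst control may oppose the substrate bias). The fallback sets out from 20 and comes back at 21, relying on separation and recycling instead of reagent control. Compound 20 is reduced with NaBH4/CeCl3 (MeOH, −40 °C); 21 is separated from the (10R)-epimer F7, and F7 is oxidised with Dess–Martin periodinane back to 20 and resubmitted.

**Further compounds**
F1 | step 9 | diol Weinreb amide (6S,7R), from lactone opening of 10 | O[C@@H](CC/C(C)=C\CO[Si](c1ccccc1)(c1ccccc1)C(C)(C)C)[C@](C)(O)CCC(=O)N(C)OC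
F2 | step 9 | hydroxy alkoxymalonate (malonate on the C6 oxygen, free C7–OH) | COC(=O)C(O[C@@H](CC/C(C)=C\CO[Si](c1ccccc1)(c1ccccc1)C(C)(C)C)[C@](C)(O)CCC(=O)N(C)OC)C(=O)OC
F3 | step 9 | cyclic alkoxymalonate, methyl (5S,6R)-dioxanone-3-carboxylate with C3–H | COC(=O)C1O[C@@H](CC/C(C)=C\CO[Si](c2ccccc2)(c2ccccc2)C(C)(C)C)[C@@](C)(CCC(=O)N(C)OC)OC1=O
F4 | step 11 | TBS ketene acetal of 17 | CON(C)C(=O)CCC1=C(O[Si](C)(C)C(C)(C)C)O[C@](C)(CCC(=O)N(C)OC)[C@H](CC/C(C)=C\CO[Si](c2ccccc2)(c2ccccc2)C(C)(C)C)O1
F5 | step 11 | dialdehyde TBS ketene acetal | O=CCCC1=C(O[Si](C)(C)C(C)(C)C)O[C@](C)(CCC=O)[C@H](CC/C(C)=C\CO[Si](c2ccccc2)(c2ccccc2)C(C)(C)C)O1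
F6 | step 11 | bicyclic (10S)-hydroxy C14 aldehyde | O=CCC[C@@]12O[C@@H](CC/C(C)=C\CO[Si](c3ccccc3)(c3ccccc3)C(C)(C)C)[C@@](C)(CC[C@@H]1O)OC2=O
F7 | step 12 | (10R)-epimer of 21 | CON(C)C(=O)CC[C@@]12O[C@@H](CC/C(C)=C\CO[Si](c3ccccc3)(c3ccccc3)C(C)(C)C)[C@@](C)(CC[C@H]1O)OC2=O
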